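Molar is the unit I reckon in here. I read the runs as substrate (S) having two exits, to target at k_T[S] and through reagent (R) at k[S][R], so that a moment's share of target, the selectivity, is c/(c+[R]), with c = k_T/k a concentration, and target formed is c·ln(R_start/R_end).

| flask | substrate | reagent | temperature | remark | time |
|---|---|---|---|---|---|
| Friday's | 0.050 M | 0.060 M | 60 °C | run made earlier |  |
| Sunday's | 0.075 M | 0.060 M | 60 °C | run made earlier |  |
| spring | 0.050 M (in portions, 3, over 5.0 h) | 0.0600 M | 60 °C | first portion at the start, last at 5.0 h | 25 h |
| midnight | 0.050 M | 0.0600 M (fed, over 5.0 h) | 60 °C | all else is in the flask from the start; the feed brings no volume worth counting | 25 h |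
| autumn | 0.050 M (fed, over 5.0 h) | 0.0600 M | 60 °C | all else is in the flask from the start; the feed brings no volume worth counting | 25 h |
| winter | 0.050 M | 0.0600 M |  | everything together at the start at 20 °C, warmed to 60 °C at 5.0 h | 25 h |
| dawn | 0.050 M | 0.0600 M (fed, over 5.0 h) |  | the addition at 20 °C, then warmed to 60 °C; the feed brings no volume worth counting | 25 h |
| summer | 0.050 M | 0.0600 M | 60 °C | everything together at the start | 25 h |

- Friday's (time / h: target / %, substrate / %): 3.00: 13.0, 0; 8.00: 12.6, 0; 15.0: 11.6, 0; 25.0: 11.7, 1.6
- Sunday's (time / h: target / %, substrate / %): 0.667: 10.3, 20.7; 1.33: 15.9, 9.0; 3.00: 19.4, 2.5; 8.00: 21.1, 0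

(readings scatter by 1 percentage point)

1. the best flask by amount of target, in percent of the substrate charged; "all alike" if 1.5 percentage points covers them all (spring / midnight / autumn / winter / dawn / summer / all alike)
2. amount of target at the end, in percent of the substrate charged, spring
3. amount of target at the end, in percent of the substrate charged, midnight
4. amount of target at the end, in percent of the substrate charged, autumn
5. amount of target at the end, in percent of the substrate charged, winter
6. amount of target at the end, in percent of the substrate charged, dawn
7. amount of target at the end, in percent of the substrate charged, summer

- the numbers in the tables scatter by 1 percentage point (one standard deviation)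
- a reading or a percentage of target counts all its forms, free or not
- the earlier runs do not show what temperature does; that part of a forecast is a guess

Friday's target reads 12.2% on average, and since reagent spent equals substrate gone less target, 0.0161 M of reagent stands at the end, so c, the branch concentration, the reagent level at which a substrate molecule is as likely to become target as to be lost, reads 0.00465 M.

Does dosing substrate matter? That expression holds no [S], so I put spring, autumn and summer at Friday's reading, with reagent starting 12.9 times c.

Can feeding reagent beat that? Sunday's substrate falls at 0.767 /h between its second and third readings, while the balance puts mean reagent at 0.00255 M, which leaves k_T = 0.495 /h and a substrate lifetime of 2.02 h, shorter than the 5.0 h feed. In one lifetime, midnight's feed delivers reagent equal to half of the substrate charge, so I expect target near half of the substrate charge in midnight. The runs do not show what temperature does, so winter and dawn stay guesses for me.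

The forecast says midnight, with spring 12%, midnight 52%, autumn 12%, winter 11%, dawn 15% and summer 12%, and of dawn it says “Dawn's cold feed lets reagent accumulate”.

The flasks give midnight as best, with spring 11.1%, midnight 51.6%, autumn 11.1%, winter 8.12%, dawn 9.77% and summer 11.1%, crystals counted in target.

    substrate + reagent → side product A (k = 0.0280 /M/s, Ea = 72.0 kJ/mol)
    substrate → target (k = 1.20 × 10⁻⁴ /s, Ea = 112 kJ/mol)
    substrate + reagent → side product B (k = 0.00110 /M/s, Ea = 63.0 kJ/mol)
    crystals ⇌ target, rate k4*(cs4 - [target]) while solid is left; crystals form when [target] > cs4 (solubility = 19.0 mM, k = 0.00170 /s)
    substrate + target → side product C (k = 7.30 × 10⁻⁵ /M/s, Ea = 96.0 kJ/mol)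
    (constants at 60 °C)

Read backwards through c, midnight's 51.6% means a mean reagent of 0.00436 M, and summer's 11.1% means 0.0372 M. At the start of winter, at 20 °C, substrate goes to side product A 100 times as fast as to target, against 12.9 from c at 60 °C, so c there, with side product B left aside, is 5.97 × 10⁻⁴ M. With dawn's mean reagent of 0.0242 M over the first 5.0 h, the share is 2.41% with that cold c and 16.1% with Friday's, and dawn gives 9.77%.

The numbers in the tables come from a simulation for substances that don't exist; scatter was added.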